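**Plan**
Retrosynthesis first cuts the O–S bond of the 4'-sulfate and the benzyl ethers, then takes the flavonol back to its dihydroflavonol, where C4 (carbonyl) and C3 (carbinol) of ring C form an acyloin pair once the C2=C3 double bond is saturated.
That acyloin is cut at C3–C4 to a ring A benzaldehyde whose O1 carries a CH(aryl)–CHO unit; the O1–C2 ether bond and the C2–C3 bond (vinyl addition to the ring B aldehyde) are cut last.
Forward, the ring A and ring B building blocks are protected separately and joined at O1–C2, the vinyl group is cleaved to the second aldehyde, and ring C is closed by a carbene-catalysed intramolecular benzoin reaction.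
The 3-hydroxyflavanone is then oxidised to the flavonol, O3 is benzylated, the 4'-acetal is removed, the 4'-phenol is sulfated and the benzyl ethers are hydrogenolysed.
The target has no stereocentre; C2 and C3 of the intermediates are racemic, C3 settles trans by enolisation, and both are erased in the oxidation.

Key step: step 7

Assumption: the target is drawn as the free hydrogen sulfate, so the sulfate is carried as its sodium salt and the acid form is released only at the end by cation exchange in the cold; every chiral intermediate is racemic and one enantiomer is drawn.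

Step 1
Reactants: 1 2,4,6-trihydroxybenzaldehyde
Product: 2 2,4-bis(benzyloxy)-6-hydroxybenzaldehyde
Conditions: BnBr (2.05 equiv), K2CO3 (2.2 equiv), DMF, 0 °C to rt
Reagents that add atoms: benzyl bromide, BrCc1ccccc1
Why: Williamson etherification under mild carbonate conditions alkylates the 4-hydroxyl and one of the two equivalent ortho hydroxyls, while the last ortho hydroxyl, hydrogen-bonded to the formyl oxygen and least nucleophilic, is expected to stay free.

Step 2
Reactants: 3 3,4-dihydroxybenzaldehyde
Product: 4 3-hydroxy-4-(methoxymethoxy)benzaldehyde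
Conditions: MOMCl (1.05 equiv), K2CO3 (1.1 equiv), acetone, 0 °C to rt
Reagents that add atoms: chloromethyl methyl ether, COCCl
Why: Regioselective Williamson-type O-alkylation, because the 4-hydroxyl is para to the formyl group and the more acidic, so one equivalent of weak base forms and alkylates the 4-phenoxide in preference to the 3-hydroxyl.

Step 3
Reactants: 4 3-hydroxy-4-(methoxymethoxy)benzaldehyde
Product: 5 3-(benzyloxy)-4-(methoxymethoxy)benzaldehyde
Conditions: BnBr (1.2 equiv), K2CO3 (1.5 equiv), DMF, rt
Reagents that add atoms: benzyl bromide, BrCc1ccccc1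
Why: Williamson etherification of the remaining phenol; the methoxymethyl acetal and the aldehyde are inert to K2CO3 and benzyl bromide.

Step 4
Reactants: 5 3-(benzyloxy)-4-(methoxymethoxy)benzaldehyde; 6 vinylmagnesium bromide
Product: 7 1-[3-(benzyloxy)-4-(methoxymethoxy)phenyl]prop-2-en-1-ol (racemic; R enantiomer drawn)
Conditions: THF, −78 °C to 0 °C; then aq. NH4Cl
Reagents that add atoms: none
Why: Grignard 1,2-addition to the aryl aldehyde gives the allylic benzylic alcohol; the new stereocentre forms without control (racemic), which is harmless because it is destroyed in step 8.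

Step 5
Reactants: 2 2,4-bis(benzyloxy)-6-hydroxybenzaldehyde; 7 1-[3-(benzyloxy)-4-(methoxymethoxy)phenyl]prop-2-en-1-ol
Product: 8 2,4-bis(benzyloxy)-6-({1-[3-(benzyloxy)-4-(methoxymethoxy)phenyl]prop-2-en-1-yl}oxy)benzaldehyde (racemic; S enantiomer drawn)
Conditions: PPh3 (1.5 equiv), DIAD (1.5 equiv), toluene, −20 °C to rt
Reagents that add atoms: none
Why: Mitsunobu etherification, in which the acidic ortho-formyl phenol protonates the betaine and its phenoxide displaces the oxyphosphonium group at the carbinol carbon (SN2 with inversion, of no consequence for racemic material), with low temperature and a non-polar solvent chosen to hold back ionisation and allylic transposition.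

Step 6
Reactants: 8 2,4-bis(benzyloxy)-6-({1-[3-(benzyloxy)-4-(methoxymethoxy)phenyl]prop-2-en-1-yl}oxy)benzaldehyde
Product: 10 2,4-bis(benzyloxy)-6-{1-[3-(benzyloxy)-4-(methoxymethoxy)phenyl]-2-oxoethoxy}benzaldehyde (racemic; R enantiomer drawn), via vicinal diol 9 (not isolated)
Conditions: OsO4 (2 mol%), NaIO4 (4 equiv), 2,6-lutidine (2 equiv), 1,4-dioxane–H2O (3:1), rt; crude dialdehyde used at once under argon
Reagents that add atoms: osmium tetroxide (catalytic oxygen carrier), O=[Os](=O)(=O)=O; sodium periodate (NaIO4), [Na+].[O-]I(=O)(=O)=O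
Why: Lemieux–Johnson oxidation, in which catalytic osmium tetroxide dihydroxylates the only alkene and periodate cleaves the diol and reoxidises osmium, while 2,6-lutidine keeps the medium near neutral so that the aryl aldehyde, the benzyl ethers and the methoxymethyl acetal are untouched.

Step 7
Reactants: 10 2,4-bis(benzyloxy)-6-{1-[3-(benzyloxy)-4-(methoxymethoxy)phenyl]-2-oxoethoxy}benzaldehyde
Product: 11 trans-5,7-bis(benzyloxy)-2-[3-(benzyloxy)-4-(methoxymethoxy)phenyl]-3-hydroxychroman-4-one (5,7,3'-tri-O-benzyl-4'-O-methoxymethyl-dihydroquercetin; racemic; 2R,3R drawn)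
Conditions: 2-(pentafluorophenyl)-6,7-dihydro-5H-pyrrolo[2,1-c][1,2,4]triazol-2-ium tetrafluoroborate (20 mol%), Et3N (20 mol%), toluene (0.02 M), rt, argon
Reagents that add atoms: none
Why: The triazolylidene released by triethylamine adds reversibly to an aldehyde carbon, a proton shift gives the enaminol acyl-anion equivalent, and this adds to the second aldehyde and then releases the carbene, joining C4 and C3 as ketone and carbinol; the closest known reactions are the carbene-catalysed crossed benzoin cyclisation of 2-(2-oxoalkoxy)benzaldehydes to 3-hydroxychroman-4-ones and the acyloin cyclisation of dialdehydes. Ring C closes in the 6-exo-trig mode. The α-branched aliphatic aldehyde is the better acceptor and the poorer acyl donor, so the ring A aldehyde should be the donor; if the roles are reversed, the same ring closure gives the 4-hydroxychroman-3-one, which tautomerises through the shared enediol to the aryl-conjugated 3-hydroxy-4-ketone. The one new stereocentre, C3, is under thermodynamic control, since it lies α to the ketone, equilibrates through the enol under the amine and settles trans to the C2 aryl group with both substituents equatorial. The step needs cyclisation to win over intermolecular benzoin coupling and over loss of the ring A phenoxide from an enaminol formed at the aliphatic aldehyde; the six-atom tether and the α-branching of that aldehyde in the substrate, helped by high dilution, the weakly basic N-pentafluorophenyl carbene and a substoichiometric amine, are relied on for this. Both stereocentres are removed in step 8, so neither the cis/trans outcome nor the racemic nature of the material matters.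

Step 8
Reactants: 11 trans-5,7-bis(benzyloxy)-2-[3-(benzyloxy)-4-(methoxymethoxy)phenyl]-3-hydroxychroman-4-one
Product: 13 5,7-bis(benzyloxy)-2-[3-(benzyloxy)-4-(methoxymethoxy)phenyl]-3-hydroxy-4H-chromen-4-one (5,7,3'-tri-O-benzyl-4'-O-methoxymethyl-quercetin), via flavan-3,4-dione 12 (not isolated)
Conditions: Dess–Martin periodinane (1.1 equiv), CH2Cl2, 0 °C to rt
Reagents that add atoms: none
Why: Dess–Martin oxidation of the acyloin gives the 1,2-dione, whose C2–H enolises to the aromatic, hydrogen-bonded 3-hydroxychromen-4-one so that both stereocentres disappear, a small excess of oxidant at low temperature being used to spare the electron-rich flavonol.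

Step 9
Reactants: 13 5,7-bis(benzyloxy)-2-[3-(benzyloxy)-4-(methoxymethoxy)phenyl]-3-hydroxy-4H-chromen-4-one
Product: 14 3,5,7-tris(benzyloxy)-2-[3-(benzyloxy)-4-(methoxymethoxy)phenyl]-4H-chromen-4-one
Conditions: BnBr (1.5 equiv), K2CO3 (2 equiv), DMF, 50 °C
Reagents that add atoms: benzyl bromide, BrCc1ccccc1
Why: Williamson etherification of the only free hydroxyl (the 3-enol), needed so that the later sulfation can reach the 4'-oxygen alone.

Step 10
Reactants: 14 3,5,7-tris(benzyloxy)-2-[3-(benzyloxy)-4-(methoxymethoxy)phenyl]-4H-chromen-4-one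
Product: 15 3,5,7-tris(benzyloxy)-2-[3-(benzyloxy)-4-hydroxyphenyl]-4H-chromen-4-one (3,5,7,3'-tetra-O-benzylquercetin)
Conditions: 3 M aq. HCl (cat.), MeOH–THF (1:1), 50 °C
Reagents that add atoms: none
Why: Acid-catalysed cleavage of the methoxymethyl acetal by transacetalisation to methanol, which benzyl aryl ethers and the flavone core tolerate in dilute HCl at this temperature.

Step 11
Reactants: 15 3,5,7-tris(benzyloxy)-2-[3-(benzyloxy)-4-hydroxyphenyl]-4H-chromen-4-one
Product: 16 sodium 2-(benzyloxy)-4-[3,5,7-tris(benzyloxy)-4-oxo-4H-chromen-2-yl]phenyl sulfate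
Conditions: SO3·pyridine (5 equiv), pyridine, rt to 40 °C; then aq. NaHCO3
Reagents that add atoms: sulfur trioxide–pyridine complex, [O-]S(=O)(=O)[n+]1ccccc1; sodium hydrogen carbonate (NaHCO3), [Na+].OC([O-])=O
Why: O-Sulfation of the single free phenol with the SO3·pyridine complex, the sulfate monoester being isolated as its stable sodium salt after bicarbonate treatment.

Step 12
Reactants: 16 sodium 2-(benzyloxy)-4-[3,5,7-tris(benzyloxy)-4-oxo-4H-chromen-2-yl]phenyl sulfate
Product: 18 2-hydroxy-4-(3,5,7-trihydroxy-4-oxo-4H-chromen-2-yl)phenyl hydrogen sulfate (quercetin 4'-O-sulfate; target), via quercetin 4'-O-sulfate sodium salt 17 (not isolated)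
Conditions: H2 (1 atm), 10% Pd/C, THF–MeOH (1:1), rt; filter; then Dowex 50W-X8 (H+ form), H2O–MeOH, 0 °C; freeze-dry
Reagents that add atoms: none
Why: Catalytic hydrogenolysis over palladium removes the four benzyl ethers while the aryl sulfate salt and the flavonol double bond should stay intact, and strongly acidic cation-exchange resin in the cold then swaps sodium for a proton to give the free hydrogen sulfate.

**Compound list**
1 | 2,4,6-trihydroxybenzaldehyde | O=Cc1c(O)cc(O)cc1O | starting material
2 | 2,4-bis(benzyloxy)-6-hydroxybenzaldehyde | O=Cc1c(OCc2ccccc2)cc(OCc2ccccc2)cc1O | intermediate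
3 | 3,4-dihydroxybenzaldehyde | O=Cc1ccc(O)c(O)c1 | starting material
4 | 3-hydroxy-4-(methoxymethoxy)benzaldehyde | O=Cc1ccc(OCOC)c(O)c1 | intermediate
5 | 3-(benzyloxy)-4-(methoxymethoxy)benzaldehyde | O=Cc1ccc(OCOC)c(OCc2ccccc2)c1 | intermediate
6 | vinylmagnesium bromide | C=C[Mg]Br | starting material
7 | 1-[3-(benzyloxy)-4-(methoxymethoxy)phenyl]prop-2-en-1-ol (racemic; R drawn) | O[C@H](C=C)c1ccc(OCOC)c(OCc2ccccc2)c1 | intermediate
8 | 2,4-bis(benzyloxy)-6-({1-[3-(benzyloxy)-4-(methoxymethoxy)phenyl]prop-2-en-1-yl}oxy)benzaldehyde (racemic; S drawn) | O=Cc1c(OCc2ccccc2)cc(OCc2ccccc2)cc1O[C@@H](C=C)c1ccc(OCOC)c(OCc2ccccc2)c1 | intermediate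
9 | 2,4-bis(benzyloxy)-6-{1-[3-(benzyloxy)-4-(methoxymethoxy)phenyl]-2,3-dihydroxypropoxy}benzaldehyde (not isolated; racemic; mixture of diastereomers at the secondary carbinol) | O=Cc1c(OCc2ccccc2)cc(OCc2ccccc2)cc1O[C@@H](C(O)CO)c1ccc(OCOC)c(OCc2ccccc2)c1 | intermediate
10 | 2,4-bis(benzyloxy)-6-{1-[3-(benzyloxy)-4-(methoxymethoxy)phenyl]-2-oxoethoxy}benzaldehyde (racemic; R drawn) | O=Cc1c(OCc2ccccc2)cc(OCc2ccccc2)cc1O[C@@H](C=O)c1ccc(OCOC)c(OCc2ccccc2)c1 | intermediate
11 | trans-5,7-bis(benzyloxy)-2-[3-(benzyloxy)-4-(methoxymethoxy)phenyl]-3-hydroxychroman-4-one (racemic; 2R,3R drawn) | O=C1c2c(OCc3ccccc3)cc(OCc3ccccc3)cc2O[C@H](c2ccc(OCOC)c(OCc3ccccc3)c2)[C@H]1O | intermediate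
12 | 5,7-bis(benzyloxy)-2-[3-(benzyloxy)-4-(methoxymethoxy)phenyl]chromane-3,4-dione (not isolated; racemic; 2R drawn) | O=C1c2c(OCc3ccccc3)cc(OCc3ccccc3)cc2O[C@H](c2ccc(OCOC)c(OCc3ccccc3)c2)C1=O | intermediate
13 | 5,7-bis(benzyloxy)-2-[3-(benzyloxy)-4-(methoxymethoxy)phenyl]-3-hydroxy-4H-chromen-4-one | O=c1c(O)c(-c2ccc(OCOC)c(OCc3ccccc3)c2)oc2cc(OCc3ccccc3)cc(OCc3ccccc3)c12 | intermediate
14 | 3,5,7-tris(benzyloxy)-2-[3-(benzyloxy)-4-(methoxymethoxy)phenyl]-4H-chromen-4-one | O=c1c(OCc2ccccc2)c(-c2ccc(OCOC)c(OCc3ccccc3)c2)oc2cc(OCc3ccccc3)cc(OCc3ccccc3)c12 | intermediate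
15 | 3,5,7-tris(benzyloxy)-2-[3-(benzyloxy)-4-hydroxyphenyl]-4H-chromen-4-one | O=c1c(OCc2ccccc2)c(-c2ccc(O)c(OCc3ccccc3)c2)oc2cc(OCc3ccccc3)cc(OCc3ccccc3)c12 | intermediate
16 | sodium 2-(benzyloxy)-4-[3,5,7-tris(benzyloxy)-4-oxo-4H-chromen-2-yl]phenyl sulfate | O=c1c(OCc2ccccc2)c(-c2ccc(OS(=O)(=O)[O-])c(OCc3ccccc3)c2)oc2cc(OCc3ccccc3)cc(OCc3ccccc3)c12.[Na+] | intermediate
17 | sodium 2-hydroxy-4-(3,5,7-trihydroxy-4-oxo-4H-chromen-2-yl)phenyl sulfate (not isolated) | O=c1c(O)c(-c2ccc(OS(=O)(=O)[O-])c(O)c2)oc2cc(O)cc(O)c12.[Na+] | intermediate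
18 | 2-hydroxy-4-(3,5,7-trihydroxy-4-oxo-4H-chromen-2-yl)phenyl hydrogen sulfate (quercetin 4'-O-sulfate) | O=c1c(O)c(-c2ccc(OS(=O)(=O)O)c(O)c2)oc2cc(O)cc(O)c12 | target

**Step count**
Total: 12 steps. Longest linear sequence: 11 steps (steps 2 to 12, from 3,4-dihydroxybenzaldehyde).

**Steps most likely to fail**

Step 7. The carbene may add mainly to the more electrophilic aliphatic aldehyde, and the enaminol formed there can expel the ring A phenoxide (internal redox fragmentation) instead of cyclising. The amine may also enolise the doubly activated C2–H and divert the material into a five-membered aldol closure. Enaminol formation at the doubly ortho-substituted ring A aldehyde may also be too slow. The fallback forms the same C3–C4 bond reductively and sets out from dialdehyde 10. SmI2 (2.5 equiv) with t-BuOH in THF at −78 °C should reduce the aryl aldehyde to its ketyl, which adds to the neighbouring aldehyde in a pinacol cyclisation. This gives 5,7-bis(benzyloxy)-2-[3-(benzyloxy)-4-(methoxymethoxy)phenyl]chromane-3,4-diol F1, expected mainly as the cis-diol. Swern oxidation of both carbinols [(COCl)2, DMSO, CH2Cl2, −78 °C; Et3N] then gives dione 12, which enolises, so the route is rejoined at flavonol 13.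

Step 5. The activated, electron-rich allylic benzylic alcohol may ionise, which would lead to allylic transposition (attack at the alkene terminus) or to C-alkylation of the phloroglucinol-type ring instead of clean O-alkylation at the carbinol carbon. The fallback sets out from alcohol 7. Methyl chloroformate and pyridine in CH2Cl2 at 0 °C give 1-[3-(benzyloxy)-4-(methoxymethoxy)phenyl]prop-2-en-1-yl methyl carbonate F2. Iridium-catalysed allylic etherification with the sodium phenoxide of 2 ([Ir(cod)Cl]2, a binaphthol-derived phosphoramidite ligand, THF, rt) then follows. This reaction type delivers the branched aryl ether from aryl-substituted allyl carbonates whichever carbonate regioisomer is used. It comes back to the route at ether 8.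

Step 6. The α-aryl-α-aryloxy aldehyde may hydrate, enolise and autoxidise, or degrade during the aqueous periodate reaction and work-up. The fallback sets out from alkene 8. Ozonolysis in CH2Cl2–MeOH at −78 °C with NaBH4 work-up reduces the ozonide and the ring A aldehyde together. This gives the stable, purifiable {2,4-bis(benzyloxy)-6-[1-(3-(benzyloxy)-4-(methoxymethoxy)phenyl)-2-hydroxyethoxy]phenyl}methanol F3. Double Dess–Martin oxidation in dry CH2Cl2, followed by a brief cold bicarbonate wash and drying, then delivers dialdehyde 10 for immediate use in step 7.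

**Further compounds**
F1 | step 7 | 5,7-bis(benzyloxy)-2-[3-(benzyloxy)-4-(methoxymethoxy)phenyl]chromane-3,4-diol (racemic; 3,4-cis and 2,3-trans isomer drawn, 2R,3S,4S) | O[C@H]1c2c(OCc3ccccc3)cc(OCc3ccccc3)cc2O[C@H](c2ccc(OCOC)c(OCc3ccccc3)c2)[C@H]1O
F2 | step 5 | 1-[3-(benzyloxy)-4-(methoxymethoxy)phenyl]prop-2-en-1-yl methyl carbonate (racemic; R drawn) | COC(=O)O[C@H](C=C)c1ccc(OCOC)c(OCc2ccccc2)c1
F3 | step 6 | {2,4-bis(benzyloxy)-6-[1-(3-(benzyloxy)-4-(methoxymethoxy)phenyl)-2-hydroxyethoxy]phenyl}methanol (racemic; R drawn) | OCc1c(OCc2ccccc2)cc(OCc2ccccc2)cc1O[C@@H](CO)c1ccc(OCOC)c(OCc2ccccc2)c1
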